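**Plan**

1. Numbering used here: ring C1 (OAc), C2 (OBz), C3=C4, C5 (OBz), C6 (OH and C7H2OBz).
2. The retrosynthesis cuts C3=C4 and C5–C6. The tertiary carbinol C6, its neighbour C5(OBz) and the alkene C4=C3 form a 1-ene-3,4-diol monoester unit inside a cyclohex-3-ene ring. This is the retron for carbonyl acyloxyallylation (C5–C6) followed in the same flask by ring-closing metathesis (C3=C4).
3. This leaves the ene-ketone CH2=CH–CH(OBz)–CH(OAc)–CO–CH2OBz (C3, C2, C1, C6, C7) and 3-bromopropenyl benzoate (C5, C4 and one carbon lost as ethylene).
4. The ene-ketone is L-sorbose in disguise: sugar C3/C4 are C1/C2, the anomeric C2 is the ketone C6 and sugar C1 is C7. The furanose is a temporary ring; zinc fragmentation of its 6-iodide unmasks the vinyl group and the ketone together.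
5. Forward: benzoate, iodide and acetate are installed on diacetone-L-sorbose, the sugar ring is fragmented, and one convergent operation then joins the two fragments at the fully substituted C6, closes the only carbocycle and gives the target with all four esters in place.
6. Stereochemistry: C1 and C2 come from L-sorbose; C6 from Felkin–Anh 1,2-induction by C1; C5 from the chair transition state of the Z-allylindium.

Key step: step 8

Remark: bromide 10 forms and is used as an E/Z mixture, both isomers being expected to give the same allylindium species; 6 is an anomeric mixture, which is immaterial because the anomeric carbon becomes the ketone carbon.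

**Route**

Step 1
Reactants: 1 2,3:4,6-di-O-isopropylidene-α-L-sorbofuranose
Product: 2 1-O-benzoyl-2,3:4,6-di-O-isopropylidene-α-L-sorbofuranose
Conditions: BzCl, pyridine, DMAP (cat.), CH2Cl2, 0 °C to rt
Reagents that add atoms: benzoyl chloride, O=C(Cl)c1ccccc1
Why: O-acylation (nucleophilic acyl substitution) of the only free hydroxyl, the primary C1–OH of the sugar, should install the benzoate that ends as the exocyclic CH2OBz (C7) without touching a stereocentre.

Step 2
Reactants: 2 1-O-benzoyl-2,3:4,6-di-O-isopropylidene-α-L-sorbofuranose
Product: 3 1-O-benzoyl-2,3-O-isopropylidene-α-L-sorbofuranose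
Conditions: AcOH/H2O (3:2), 40 °C
Reagents that add atoms: none
Why: Selective acid-catalysed acetal hydrolysis should remove the six-membered 4,6-O-isopropylidene ring, which is more labile than the five-membered anomeric 2,3-ketal, and leave the benzoate and the furanose intact.

Step 3
Reactants: 3 1-O-benzoyl-2,3-O-isopropylidene-α-L-sorbofuranose
Product: 4 1-O-benzoyl-6-deoxy-6-iodo-2,3-O-isopropylidene-α-L-sorbofuranose
Conditions: I2, PPh3, imidazole, toluene, 60 °C
Reagents that add atoms: iodine, [I][I]
Why: Appel-type iodination (SN2 displacement of the alkoxyphosphonium ion by iodide) should act only at the primary C6–OH, because the secondary C4–OH on the furanose is displaced far more slowly.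

Step 4
Reactants: 4 1-O-benzoyl-6-deoxy-6-iodo-2,3-O-isopropylidene-α-L-sorbofuranose
Product: 5 1,4-di-O-benzoyl-6-deoxy-6-iodo-2,3-O-isopropylidene-α-L-sorbofuranose
Conditions: BzCl, pyridine, DMAP (cat.), CH2Cl2, 0 °C
Reagents that add atoms: benzoyl chloride, O=C(Cl)c1ccccc1
Why: O-acylation of the remaining secondary C4–OH should give the benzoate that becomes the C2 benzoate of the target, with retention at that carbon because its C–O bond is not broken.

Step 5
Reactants: 5 1,4-di-O-benzoyl-6-deoxy-6-iodo-2,3-O-isopropylidene-α-L-sorbofuranose
Product: 6 2,3-di-O-acetyl-1,4-di-O-benzoyl-6-deoxy-6-iodo-L-sorbofuranose (anomers)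
Conditions: Ac2O, AcOH, H2SO4 (cat.), 0 °C to rt
Reagents that add atoms: acetic anhydride, CC(=O)OC(C)=O
Why: Acid-catalysed acetolysis of the anomeric isopropylidene ketal through the furanosyl oxocarbenium ion should turn O3 into the acetate needed at C1 of the target and the anomeric oxygen into a leaving group for the next step, the configuration at sugar C3 being untouched.

Step 6
Reactants: 6 2,3-di-O-acetyl-1,4-di-O-benzoyl-6-deoxy-6-iodo-L-sorbofuranose (anomers)
Product: 7 (3S,4R)-3-acetoxy-2-oxohex-5-ene-1,4-diyl dibenzoate
Conditions: Zn dust (activated), THF/H2O (9:1), sonication, 40 °C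
Reagents that add atoms: none
Why: Bernet–Vasella reductive fragmentation (zinc insertion into C6–I, β-elimination of the ring oxygen, collapse of the anomeric hemiketal acetate with loss of acetate) should open the furanose to the vinyl group and the ketone without touching the two carbinol stereocentres.

Step 7
Reactants: 8 acrolein; 9 benzoyl bromide
Product: 10 3-bromoprop-1-en-1-yl benzoate (E/Z mixture)
Conditions: ZnCl2 (cat.), CH2Cl2, −20 °C to 0 °C
Reagents that add atoms: none
Why: Lewis-acid-promoted 1,4-addition of the acyl bromide across the enal (O-acylation with conjugate delivery of bromide) should give the bifunctional three-carbon reagent that carries the future C5 benzoate.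

Step 8
Reactants: 7 (3S,4R)-3-acetoxy-2-oxohex-5-ene-1,4-diyl dibenzoate; 10 3-bromoprop-1-en-1-yl benzoate (E/Z mixture)
Product: 12 [(1R,2S,5R,6S)-6-acetoxy-2,5-bis(benzoyloxy)-1-hydroxycyclohex-3-en-1-yl]methyl benzoate (the target), via octadiene 11 (not isolated)
Conditions: In powder, 10 (1.2 equiv), THF, rt; then dilution with CH2Cl2, second-generation Hoveyda–Grubbs catalyst (5 mol %), 40 °C
Reagents that add atoms: none
Why: Indium inserts into the allylic C–Br bond of 10 and the resulting γ-(benzoyloxy)allylindium adds through its oxygen-bearing γ-carbon to the ketone of 7 (Barbier-type carbonyl acyloxyallylation), making the C5–C6 bond and the tertiary carbinol; without isolation the ruthenium carbene then joins the two terminal vinyl groups of 11 by ring-closing olefin metathesis, making the C3=C4 double bond with loss of ethylene. The closest known reaction types are the indium-mediated acyloxyallylation of carbonyl compounds with 3-bromopropenyl esters and the metathesis closure of sugar-derived octa-1,7-dienes to polyoxygenated cyclohexenes. The six-membered carbocycle is closed by metathesis of the 1,7-diene through a ruthenacyclobutane, the cis ring alkene being the only geometry the ring allows. C6 is set by 1,2-induction from C1 under the polar Felkin–Anh (Cornforth) model, the weakly coordinating acetate lying anti to the incoming carbon, which should place the new hydroxyl cis to the C1 acetate on the ring; C5 is set in a chair-like six-membered transition state of the Z-configured allylindium (benzoate carbonyl bound to indium) with the branched C1 arm of the ketone equatorial, which should place the C5 benzoate trans to the C6 hydroxyl. The step needs γ- over α-attack of the allyl metal, non-chelation facial control and reaction at the ketone in the presence of four esters; these rest on the SE2′ preference of allylindium reagents, the poor chelating ability of acyloxy groups and the inertness of organoindium species toward esters, while only the two monosubstituted alkenes of 11 can enter metathesis.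

**Compound list**

1 | 2,3:4,6-di-O-isopropylidene-α-L-sorbofuranose | OC[C@]1(OC(C)(C)O2)[C@@H]2[C@@H]3OC(C)(C)OC[C@@H]3O1 | starting material
2 | 1-O-benzoyl-2,3:4,6-di-O-isopropylidene-α-L-sorbofuranose | O=C(OC[C@]1(OC(C)(C)O2)[C@@H]2[C@@H]3OC(C)(C)OC[C@@H]3O1)c1ccccc1 | intermediate
3 | 1-O-benzoyl-2,3-O-isopropylidene-α-L-sorbofuranose | O=C(OC[C@]1(OC(C)(C)O2)[C@@H]2[C@H](O)[C@H](CO)O1)c1ccccc1 | intermediate
4 | 1-O-benzoyl-6-deoxy-6-iodo-2,3-O-isopropylidene-α-L-sorbofuranose | O=C(OC[C@]1(OC(C)(C)O2)[C@@H]2[C@H](O)[C@H](CI)O1)c1ccccc1 | intermediate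
5 | 1,4-di-O-benzoyl-6-deoxy-6-iodo-2,3-O-isopropylidene-α-L-sorbofuranose | O=C(OC[C@]1(OC(C)(C)O2)[C@@H]2[C@H](OC(=O)c3ccccc3)[C@H](CI)O1)c1ccccc1 | intermediate
6 | 2,3-di-O-acetyl-1,4-di-O-benzoyl-6-deoxy-6-iodo-L-sorbofuranose (anomeric mixture) | O=C(OCC1(OC(C)=O)[C@@H](OC(C)=O)[C@H](OC(=O)c2ccccc2)[C@H](CI)O1)c1ccccc1 | intermediate
7 | (3S,4R)-3-acetoxy-2-oxohex-5-ene-1,4-diyl dibenzoate | O=C(OCC(=O)[C@@H](OC(C)=O)[C@H](OC(=O)c1ccccc1)C=C)c1ccccc1 | intermediate
8 | acrolein | C=CC=O | starting material
9 | benzoyl bromide | O=C(Br)c1ccccc1 | starting material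
10 | 3-bromoprop-1-en-1-yl benzoate (E/Z mixture) | O=C(OC=CCBr)c1ccccc1 | intermediate
11 | (3S,4R,5S,6R)-5-acetoxy-4-[(benzoyloxy)methyl]-4-hydroxyocta-1,7-diene-3,6-diyl dibenzoate (not isolated) | CC(=O)O[C@@H]([C@H](OC(=O)c1ccccc1)C=C)[C@@](O)(COC(=O)c1ccccc1)[C@@H](OC(=O)c1ccccc1)C=C | intermediate
12 | [(1R,2S,5R,6S)-6-acetoxy-2,5-bis(benzoyloxy)-1-hydroxycyclohex-3-en-1-yl]methyl benzoate | CC(=O)O[C@H]1[C@H](OC(=O)c2ccccc2)C=C[C@H](OC(=O)c2ccccc2)[C@]1(O)COC(=O)c1ccccc1 | target

Total step count: 8. Longest linear sequence: 7 steps (steps 1 to 6 and step 8).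

**Steps most likely to fail, and fallbacks**

Step 8. The two ketone substituents differ only moderately in size, so the simple diastereoselection at C5 in the chair transition state may be low. Facial selectivity at C6 may also be eroded by competing chelation. Residual enol ester may tie up the ruthenium carbene and stall the ring closure. The fallback sets out from 7 and comes back at 12. It introduces the C5 oxygen after ring closure, under cyclic control.
- Indium-mediated Barbier addition of plain allyl bromide (C=CCBr; In, THF/H2O, where acyloxy chelation is negligible) creates only the C6 centre, under the same Felkin–Anh bias, and should give (3R,4S,5S)-4-acetoxy-5-[(benzoyloxy)methyl]-5-hydroxyocta-1,7-dien-3-yl benzoate F1.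
- Ring-closing metathesis with second-generation Hoveyda–Grubbs catalyst closes it to [(1S,5R,6S)-6-acetoxy-5-(benzoyloxy)-1-hydroxycyclohex-3-en-1-yl]methyl benzoate F2.
- Allylic hydroxylation of the only allylic methylene (SeO2 cat., t-BuOOH, CH2Cl2) should give [(1R,5R,6S)-6-acetoxy-5-(benzoyloxy)-1,2-dihydroxycyclohex-3-en-1-yl]methyl benzoate (C2 epimers) F3.
- The epimer with the new hydroxyl trans to the tertiary hydroxyl is benzoylated directly (BzCl, pyridine). The cis epimer is inverted by Mitsunobu esterification with benzoic acid (PPh3, DIAD). Both converge on 12.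

Step 6. The newly formed α-acyloxy ketone may be reduced further by zinc (reductive loss of an acyloxy group), or acyl groups may migrate while the ketone sits with the metal. The fallback sets out from 6 and comes back at 12. The fragmentation is merged with the carbon–carbon bond formation as a tandem fragmentation–acyloxyallylation. Iodide 6 is added slowly to zinc dust in THF/H2O that already holds the allylindium reagent made from 10 and indium, so that ketone 7 is trapped as it forms. The diene 11 is then isolated and cyclized with the same ruthenium catalyst to 12. No new compound is needed.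

Step 5. Under the strongly acidic acetolysis the furanose ring may be cleaved, the anomeric acetate may eliminate, or acyl groups may scramble. The fallback sets out from 5 and comes back at 7. The order is reversed. Zinc fragmentation of 5 (Zn dust, THF/H2O) lets the anomeric hemiketal collapse with loss of acetone and should free the C3 hydroxyl, giving (3S,4R)-3-hydroxy-2-oxohex-5-ene-1,4-diyl dibenzoate F4. This α-ketol is then acetylated under non-basic Lewis-acid catalysis (Ac2O, Sc(OTf)3 cat., MeCN, −20 °C) to 7, which avoids base-induced β-elimination of the neighbouring benzoate.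

**Further compounds**

F1 | step 8 | (3R,4S,5S)-4-acetoxy-5-[(benzoyloxy)methyl]-5-hydroxyocta-1,7-dien-3-yl benzoate | CC(=O)O[C@@H]([C@H](OC(=O)c1ccccc1)C=C)[C@@](O)(COC(=O)c1ccccc1)CC=C
F2 | step 8 | [(1S,5R,6S)-6-acetoxy-5-(benzoyloxy)-1-hydroxycyclohex-3-en-1-yl]methyl benzoate | CC(=O)O[C@H]1[C@H](OC(=O)c2ccccc2)C=CC[C@]1(O)COC(=O)c1ccccc1
F3 | step 8 | [(1R,5R,6S)-6-acetoxy-5-(benzoyloxy)-1,2-dihydroxycyclohex-3-en-1-yl]methyl benzoate (C2 epimers) | CC(=O)O[C@H]1[C@H](OC(=O)c2ccccc2)C=CC(O)[C@]1(O)COC(=O)c1ccccc1
F0 | step 6 | none | none
F4 | step 5 | (3S,4R)-3-hydroxy-2-oxohex-5-ene-1,4-diyl dibenzoate | O=C(OCC(=O)[C@@H](O)[C@H](OC(=O)c1ccccc1)C=C)c1ccccc1
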